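**Retrosynthetic overview**

- Numbering: bridgeheads C1 and C5, carbonyl carbons C2 and C4 around benzoyl-bearing C3, C6 (CH2), C7 (endo prenyl), C8 (CMe2), C9 (bridging C=O). Ring A is C1–C2–C3–C4–C5–C9 and ring B is C1–C8–C7–C6–C5–C9. The route rests on quaternary C8 lying between quaternary C1 and C7: C8 is what is left of a 2-methylpropanoic acid arm on C1 after loss of CO2, and C7 is the β-carbon of a but-2-ynoate hung on C5 through C6.
- Key disconnection C7–C8: ring B is closed last, by reductive decarboxylation of the N-hydroxyphthalimide ester of that acid and 6-exo-dig addition of the tertiary radical to the ynoate, on a fully substituted ring A.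
- Ring A comes first, from 2,6-dimethoxy-1,4-benzoquinone. C1 receives the acid arm (enolate 1,2-addition, reductive aromatization) and then an allyl group (oxidative para-allylation). One enol ether is opened to a 1,3-dione, the enantiomers are separated, and C5 is propargylated and then allylated anti to the C1 arm.
- After ring B: both allyl groups become prenyl by cross-metathesis, hydride adds to C7 from the exo face, the ester side chain becomes the third prenyl group, C3 is benzoylated and the methyl enol ether is cleaved.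

Key step: step 10

Assumption: the target is taken as the enolized 3-benzoyl-2,4,9-trione drawn in the SMILES (its enol tautomers interconvert), with the C7 prenyl group endo, that is, on the face of ring B that carries the C2–C3–C4 bridge.

**Route**

Step 1
Reactants: 1 2,6-dimethoxy-1,4-benzoquinone; 2 allyl 2-methylpropanoate
Product: 4 allyl 2-(1-hydroxy-2,6-dimethoxy-4-oxocyclohexa-2,5-dien-1-yl)-2-methylpropanoate, via lithium enolate 3 (not isolated)
Conditions: LiN(i-Pr)2 (1.05 equiv), THF, −78 °C; then 1 in THF, −78 °C; AcOH quench at −78 °C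
Reagents that add atoms: none
Why: Aldol-type 1,2-addition of the ester enolate to a quinone (jacaranone-type quinol synthesis) should take place at the carbonyl flanked by the two methoxy-bearing carbons, because the other carbonyl is deactivated as a doubly vinylogous ester.

Step 2
Reactants: 4 allyl 2-(1-hydroxy-2,6-dimethoxy-4-oxocyclohexa-2,5-dien-1-yl)-2-methylpropanoate
Product: 5 allyl 2-(4-hydroxy-2,6-dimethoxyphenyl)-2-methylpropanoate
Conditions: Zn dust, AcOH/THF, rt
Reagents that add atoms: none
Why: Reductive aromatization of a p-quinol: two-electron reduction of the cross-conjugated dienone expels the tertiary hydroxyl and gives the phenol with the arm para to OH, without touching the hindered allyl ester.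

Step 3
Reactants: 5 allyl 2-(4-hydroxy-2,6-dimethoxyphenyl)-2-methylpropanoate
Product: 6 allyl 2-(1-allyl-2,6-dimethoxy-4-oxocyclohexa-2,5-dien-1-yl)-2-methylpropanoate
Conditions: PhI(OAc)2 (1.1 equiv), allylSiMe3 (3 equiv), (CF3)2CHOH/CH2Cl2, −20 → 0 °C
Reagents that add atoms: allyltrimethylsilane, C=CC[Si](C)(C)C
Why: Oxidative dearomatization (oxidative Hosomi–Sakurai allylation of a para-substituted phenol): the phenoxenium ion should be trapped by the allylsilane at the para carbon, driven by formation of the doubly vinylogous ester; C1 becomes quaternary but is not yet stereogenic because its two ring arms are identical.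

Step 4
Reactants: 6 allyl 2-(1-allyl-2,6-dimethoxy-4-oxocyclohexa-2,5-dien-1-yl)-2-methylpropanoate
Product: 7 racemic allyl 2-(1-allyl-2-methoxy-4,6-dioxocyclohex-2-en-1-yl)-2-methylpropanoate
Conditions: LiOH (3 equiv), THF/H2O, 45 °C; then cold 1 M HCl to pH 3
Reagents that add atoms: lithium hydroxide, [Li+].[OH-]
Why: Vinylogous ester saponification (hydroxide addition–elimination at one of the two equivalent β-methoxy enone carbons) should stop after one cleavage because the product is a vinylogous carboxylate anion; this desymmetrization makes C1 stereogenic, as a racemate, and leaves a 1,3-dione whose only carbon between two carbonyls is C5.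

Step 5
Reactants: 7 racemic allyl 2-(1-allyl-2-methoxy-4,6-dioxocyclohex-2-en-1-yl)-2-methylpropanoate
Product: 8 allyl 2-[(1R)-1-allyl-2-methoxy-4,6-dioxocyclohex-2-en-1-yl]-2-methylpropanoate
Conditions: preparative HPLC, immobilized amylose tris(3,5-dimethylphenylcarbamate) phase, hexane/EtOAc/AcOH, rt
Reagents that add atoms: none
Why: Resolution by chromatography on a chiral stationary phase selects the C1 configuration of the target at the first chiral intermediate; the alcohol-free eluent avoids re-forming the symmetric bis-enol ether, the only path to racemization.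

Step 6
Reactants: 8 allyl 2-[(1R)-1-allyl-2-methoxy-4,6-dioxocyclohex-2-en-1-yl]-2-methylpropanoate
Product: 9 allyl 2-[(1R)-1-allyl-2-methoxy-4,6-dioxo-5-(prop-2-yn-1-yl)cyclohex-2-en-1-yl]-2-methylpropanoate (C5 epimers and enol)
Conditions: KOH (1.1 equiv), propargyl bromide (1.3 equiv), H2O/THF, rt
Reagents that add atoms: propargyl bromide, C#CCBr
Why: C-Alkylation of a cyclic 1,3-dione enolate with a propargylic halide in water should occur at C5, since C3 is a vinylic CH locked in the remaining enol ether; C5 stays epimerizable at this stage.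

Step 7
Reactants: 9 allyl 2-[(1R)-1-allyl-2-methoxy-4,6-dioxo-5-(prop-2-yn-1-yl)cyclohex-2-en-1-yl]-2-methylpropanoate
Product: 10 2-[(1R,5S)-1,5-diallyl-2-methoxy-4,6-dioxo-5-(prop-2-yn-1-yl)cyclohex-2-en-1-yl]-2-methylpropanoic acid (propargyl cis to the acid arm)
Conditions: Pd(PPh3)4 (5 mol %), THF, rt
Reagents that add atoms: none
Why: Tsuji–Trost allylation in which the allyl ester of the arm is the allyl donor: zerovalent palladium ionizes it, the carboxylate deprotonates the acidic 1,3-dione, and the enolate should attack the allyl complex at C5 from the face opposite the pseudoaxial tert-alkyl arm on C1 (1,3-induction), which sets C5 with the propargyl group cis to the arm and frees the acid under neutral conditions.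

Step 8
Reactants: 10 2-[(1R,5S)-1,5-diallyl-2-methoxy-4,6-dioxo-5-(prop-2-yn-1-yl)cyclohex-2-en-1-yl]-2-methylpropanoic acid
Product: 12 2-[(1R,5S)-1,5-diallyl-2-methoxy-5-(4-methoxy-4-oxobut-2-yn-1-yl)-4,6-dioxocyclohex-2-en-1-yl]-2-methylpropanoic acid, via dilithium acetylide carboxylate 11 (not isolated)
Conditions: LiN(i-Pr)2 (2.1 equiv), THF, −78 °C; ClCO2Me (1.0 equiv), −78 °C; cold dilute HCl work-up to pH 4
Reagents that add atoms: methyl chloroformate, COC(=O)Cl
Why: Acylation of a lithium acetylide with a chloroformate (alkynoate synthesis): beside CO2H the alkyne C–H is the only acidic site now that C1 and C5 are quaternary, and one equivalent of chloroformate should react with the acetylide rather than with the hindered carboxylate.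

Step 9
Reactants: 12 2-[(1R,5S)-1,5-diallyl-2-methoxy-5-(4-methoxy-4-oxobut-2-yn-1-yl)-4,6-dioxocyclohex-2-en-1-yl]-2-methylpropanoic acid
Product: 13 1,3-dioxoisoindolin-2-yl 2-[(1R,5S)-1,5-diallyl-2-methoxy-5-(4-methoxy-4-oxobut-2-yn-1-yl)-4,6-dioxocyclohex-2-en-1-yl]-2-methylpropanoate
Conditions: N-hydroxyphthalimide, N,N'-diisopropylcarbodiimide, DMAP (5 mol %), CH2Cl2, 0 °C → rt
Reagents that add atoms: N-hydroxyphthalimide, ON1C(=O)c2ccccc2C1=O
Why: Carbodiimide (Steglich-type) esterification gives the redox-active ester; the acid is used at once and never exposed to strong acid, because a free acid next to the C2 enol ether could close to an enol lactone under acid catalysis.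

Step 10
Reactants: 13 1,3-dioxoisoindolin-2-yl 2-[(1R,5S)-1,5-diallyl-2-methoxy-5-(4-methoxy-4-oxobut-2-yn-1-yl)-4,6-dioxocyclohex-2-en-1-yl]-2-methylpropanoate
Product: 14 methyl (E)-2-[(1R,5S)-1,5-diallyl-2-methoxy-8,8-dimethyl-4,9-dioxobicyclo[3.3.1]non-2-en-7-ylidene]acetate (target numbering)
Conditions: undivided cell, reticulated vitreous carbon cathode, sacrificial Zn anode, n-Bu4NPF6, (CF3)2CHOH (4 equiv), DMA, constant current (2.2 F/mol), 0 °C
Reagents that add atoms: none
Why: The cathode transfers one electron to the phthalimide ester, whose radical anion fragments to phthalimide anion, CO2 and the tertiary C8 radical; this nucleophilic radical adds to C7, the β-carbon of the but-2-ynoate held cis on C5, and the resulting α-ester vinyl radical is reduced at the cathode and protonated by (CF3)2CHOH. The closest known reaction type is the reductive decarboxylative Giese addition of tertiary N-acyloxyphthalimides (photoredox or electroreductive), run here intramolecularly as a radical cyclization onto an alkynoate. Ring B (C1–C8–C7–C6–C5–C9) closes in the 6-exo-dig mode and completes the bicyclo[3.3.1]nonane. No stereocenter is created, since C8 is gem-dimethyl and C7 is sp2, and the alkene geometry is erased in step 12. The radical must choose the alkyne over the two allyl groups and over a 1,2-acyl shift to the C9 carbonyl; polarity matching with the electron-poor alkyne and the 1,3-diaxial proximity of the two arms, fixed cis in step 7, should secure this, and a radical forms the bond between two fully substituted carbons without the steric penalty of a polar transition state.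

Step 11
Reactants: 14 methyl (E)-2-[(1R,5S)-1,5-diallyl-2-methoxy-8,8-dimethyl-4,9-dioxobicyclo[3.3.1]non-2-en-7-ylidene]acetate
Product: 15 methyl (E)-2-[(1R,5S)-2-methoxy-8,8-dimethyl-1,5-bis(3-methylbut-2-en-1-yl)-4,9-dioxobicyclo[3.3.1]non-2-en-7-ylidene]acetate
Conditions: second-generation Grubbs catalyst (5 mol %), 2-methylbut-2-ene (excess), CH2Cl2, 40 °C
Reagents that add atoms: 2-methylbut-2-ene, CC=C(C)C
Why: Olefin cross-metathesis turns both terminal allyl groups into prenyl groups; it is placed here because the alkyne is gone and the two bridgehead allyl groups now point apart and cannot ring-close, while the trisubstituted electron-poor alkylidene ester is inert.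

Step 12
Reactants: 15 methyl (E)-2-[(1R,5S)-2-methoxy-8,8-dimethyl-1,5-bis(3-methylbut-2-en-1-yl)-4,9-dioxobicyclo[3.3.1]non-2-en-7-ylidene]acetate
Product: 16 methyl 2-[(1R,5S,7R)-2-methoxy-8,8-dimethyl-1,5-bis(3-methylbut-2-en-1-yl)-4,9-dioxobicyclo[3.3.1]non-2-en-7-yl]acetate (side chain endo)
Conditions: [(Ph3P)CuH]6 (0.5 equiv), H2O (3 equiv), PhMe, rt
Reagents that add atoms: none
Why: Copper hydride conjugate reduction of the enoate: the endo face of C7 is closed by the C2–C3–C4 bridge, so hydride should arrive from the exo face and leave the CH2CO2Me group endo, which sets C7; the β-methoxy enone and the prenyl groups are not reduced.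

Step 13
Reactants: 16 methyl 2-[(1R,5S,7R)-2-methoxy-8,8-dimethyl-1,5-bis(3-methylbut-2-en-1-yl)-4,9-dioxobicyclo[3.3.1]non-2-en-7-yl]acetate
Product: 17 2-[(1R,5S,7R)-2-methoxy-8,8-dimethyl-1,5-bis(3-methylbut-2-en-1-yl)-4,9-dioxobicyclo[3.3.1]non-2-en-7-yl]acetaldehyde
Conditions: i-Bu2AlH (1.1 equiv), CH2Cl2, −78 °C; aq. potassium sodium tartrate
Reagents that add atoms: none
Why: Partial reduction of the unhindered methyl ester stops at the tetrahedral aluminium hemiacetal at −78 °C; the vinylogous ester carbonyl and the C9 ketone between two quaternary carbons should react much more slowly.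

Step 14
Reactants: 17 2-[(1R,5S,7R)-2-methoxy-8,8-dimethyl-1,5-bis(3-methylbut-2-en-1-yl)-4,9-dioxobicyclo[3.3.1]non-2-en-7-yl]acetaldehyde
Product: 18 (1R,5S,7S)-2-methoxy-8,8-dimethyl-1,5,7-tris(3-methylbut-2-en-1-yl)bicyclo[3.3.1]non-2-ene-4,9-dione
Conditions: i-PrPPh3I, n-BuLi, THF, 0 °C; then 17, −78 °C → rt
Reagents that add atoms: isopropyltriphenylphosphonium iodide, CC(C)[P+](c1ccccc1)(c1ccccc1)c1ccccc1.[I-]
Why: Wittig olefination of the aldehyde with the non-stabilized isopropylidene ylide completes the C7 prenyl group; the hindered ketones do not compete.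

Step 15
Reactants: 18 (1R,5S,7S)-2-methoxy-8,8-dimethyl-1,5,7-tris(3-methylbut-2-en-1-yl)bicyclo[3.3.1]non-2-ene-4,9-dione
Product: 20 3-benzoyl-2-methoxy-8,8-dimethyl-1,5,7-tris(3-methylbut-2-en-1-yl)bicyclo[3.3.1]non-2-ene-4,9-dione (configuration as in 18), via C3 vinyllithium 19 (not isolated)
Conditions: lithium 2,2,6,6-tetramethylpiperidide (from the amine and n-BuLi), THF, −78 °C; PhCOCl
Reagents that add atoms: benzoyl chloride, O=C(Cl)c1ccccc1
Why: Directed vinylic lithiation at C3 (α to the carbonyl, β to methoxy, no enolizable hydrogen left) followed by C-acylation is the established way to acylate C3 of such bicyclic vinylogous esters.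

Step 16
Reactants: 20 3-benzoyl-2-methoxy-8,8-dimethyl-1,5,7-tris(3-methylbut-2-en-1-yl)bicyclo[3.3.1]non-2-ene-4,9-dione
Product: 21 7-epi-clusianone (CID5471610)
Conditions: LiOH, dioxane/H2O, 90 °C; then 1 M HCl
Reagents that add atoms: lithium hydroxide, [Li+].[OH-]
Why: Hydroxide addition–elimination at C2 of the doubly activated enol ether (vinylogous ester cleavage) should release the enolized triketone without touching any stereocenter.

**Compound list**

1 | 2,6-dimethoxy-1,4-benzoquinone | COC1=CC(=O)C=C(OC)C1=O | starting material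
2 | allyl 2-methylpropanoate | CC(C)C(=O)OCC=C | starting material
3 | lithium enolate of 2 | [Li+].CC(C)=C([O-])OCC=C | intermediate
4 | allyl 2-(1-hydroxy-2,6-dimethoxy-4-oxocyclohexa-2,5-dien-1-yl)-2-methylpropanoate | CC(C)(C(=O)OCC=C)C1(O)C(OC)=CC(=O)C=C1OC | intermediate
5 | allyl 2-(4-hydroxy-2,6-dimethoxyphenyl)-2-methylpropanoate | CC(C)(C(=O)OCC=C)c1c(OC)cc(O)cc1OC | intermediate
6 | allyl 2-(1-allyl-2,6-dimethoxy-4-oxocyclohexa-2,5-dien-1-yl)-2-methylpropanoate | C=CCOC(=O)C(C)(C)C1(CC=C)C(OC)=CC(=O)C=C1OC | intermediate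
7 | racemic allyl 2-(1-allyl-2-methoxy-4,6-dioxocyclohex-2-en-1-yl)-2-methylpropanoate | C=CCOC(=O)C(C)(C)C1(CC=C)C(OC)=CC(=O)CC1=O | intermediate
8 | (1R)-enantiomer of 7 | C1C(=O)C=C(OC)[C@](CC=C)(C1=O)C(C)(C)C(=O)OCC=C | intermediate
9 | allyl 2-[(1R)-1-allyl-2-methoxy-4,6-dioxo-5-(prop-2-yn-1-yl)cyclohex-2-en-1-yl]-2-methylpropanoate | C#CCC1C(=O)C=C(OC)[C@](CC=C)(C1=O)C(C)(C)C(=O)OCC=C | intermediate
10 | 2-[(1R,5S)-1,5-diallyl-2-methoxy-4,6-dioxo-5-(prop-2-yn-1-yl)cyclohex-2-en-1-yl]-2-methylpropanoic acid | C#CC[C@@]1(CC=C)C(=O)C=C(OC)[C@](CC=C)(C1=O)C(C)(C)C(=O)O | intermediate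
11 | dilithium acetylide carboxylate of 10 | [Li+].[Li+].[C-]#CC[C@@]1(CC=C)C(=O)C=C(OC)[C@](CC=C)(C1=O)C(C)(C)C(=O)[O-] | intermediate
12 | 2-[(1R,5S)-1,5-diallyl-2-methoxy-5-(4-methoxy-4-oxobut-2-yn-1-yl)-4,6-dioxocyclohex-2-en-1-yl]-2-methylpropanoic acid | COC(=O)C#CC[C@@]1(CC=C)C(=O)C=C(OC)[C@](CC=C)(C1=O)C(C)(C)C(=O)O | intermediate
13 | N-hydroxyphthalimide ester of 12 (key-step precursor) | COC(=O)C#CC[C@@]1(CC=C)C(=O)C=C(OC)[C@](CC=C)(C1=O)C(C)(C)C(=O)ON2C(=O)c3ccccc3C2=O | intermediate
14 | methyl (E)-2-[(1R,5S)-1,5-diallyl-2-methoxy-8,8-dimethyl-4,9-dioxobicyclo[3.3.1]non-2-en-7-ylidene]acetate (key-step product) | COC(=O)/C=C1\C[C@@]2(CC=C)C(=O)C=C(OC)[C@](CC=C)(C2=O)C1(C)C | intermediate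
15 | methyl (E)-2-[(1R,5S)-2-methoxy-8,8-dimethyl-1,5-bis(3-methylbut-2-en-1-yl)-4,9-dioxobicyclo[3.3.1]non-2-en-7-ylidene]acetate | COC(=O)/C=C1\C[C@@]2(CC=C(C)C)C(=O)C=C(OC)[C@](CC=C(C)C)(C2=O)C1(C)C | intermediate
16 | methyl 2-[(1R,5S,7R)-2-methoxy-8,8-dimethyl-1,5-bis(3-methylbut-2-en-1-yl)-4,9-dioxobicyclo[3.3.1]non-2-en-7-yl]acetate | COC(=O)C[C@H]1C[C@@]2(CC=C(C)C)C(=O)C=C(OC)[C@](CC=C(C)C)(C2=O)C1(C)C | intermediate
17 | 2-[(1R,5S,7R)-2-methoxy-8,8-dimethyl-1,5-bis(3-methylbut-2-en-1-yl)-4,9-dioxobicyclo[3.3.1]non-2-en-7-yl]acetaldehyde | O=CC[C@H]1C[C@@]2(CC=C(C)C)C(=O)C=C(OC)[C@](CC=C(C)C)(C2=O)C1(C)C | intermediate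
18 | (1R,5S,7S)-2-methoxy-8,8-dimethyl-1,5,7-tris(3-methylbut-2-en-1-yl)bicyclo[3.3.1]non-2-ene-4,9-dione | CC(C)=CC[C@H]1C[C@@]2(CC=C(C)C)C(=O)C=C(OC)[C@](CC=C(C)C)(C2=O)C1(C)C | intermediate
19 | C3 vinyllithium of 18 | CC(C)=CC[C@H]1C[C@@]2(CC=C(C)C)C(=O)C([Li])=C(OC)[C@](CC=C(C)C)(C2=O)C1(C)C | intermediate
20 | 3-benzoyl-2-methoxy-8,8-dimethyl-1,5,7-tris(3-methylbut-2-en-1-yl)bicyclo[3.3.1]non-2-ene-4,9-dione | CC(C)=CC[C@H]1C[C@@]2(CC=C(C)C)C(=O)C(C(=O)c3ccccc3)=C(OC)[C@](CC=C(C)C)(C2=O)C1(C)C | intermediate
21 | 7-epi-clusianone (CID5471610) | CC(C)=CC[C@H]1C[C@@]2(CC=C(C)C)C(=O)/C(=C(/O)c3ccccc3)C(=O)[C@](CC=C(C)C)(C2=O)C1(C)C | target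

**Step count and risks**

Total step count: 16. Longest linear sequence: 16 steps (1 to 21).

Steps most likely to fail:

1. Step 3 (oxidative para-allylation). The allylsilane may attack the unsubstituted ortho carbons C3/C5 of the phenoxenium ion, after which the ring rearomatizes to an allylphenol, or the hindered para carbon C1 may be captured only by solvent or acetate. The fallback sets out from phenol 5. Both ortho positions are blocked with N-iodosuccinimide to give allyl 2-(4-hydroxy-3,5-diiodo-2,6-dimethoxyphenyl)-2-methylpropanoate F1. The same PhI(OAc)2/allylSiMe3 dearomatization, which can now end only at C1, should give allyl 2-(1-allyl-3,5-diiodo-2,6-dimethoxy-4-oxocyclohexa-2,5-dien-1-yl)-2-methylpropanoate F2. The two vinylic iodides are then removed by iodine–magnesium exchange with i-PrMgCl·LiCl at −78 °C and protonation with AcOH, which returns to dienone 6.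

2. Step 10 (key step). The tertiary radical may be diverted before it reaches C7: by 1,2-acyl migration through attack on the C9 carbonyl (ring expansion), by hydrogen abstraction from the solvent, or the phthalimide anion may add to the ynoate; the vinyl radical may also add to an allyl group. The fallback sets out from acid 12 and generates the same radical in a neutral chain process without an electrode. The acid is coupled with N-hydroxypyridine-2-thione (N,N'-diisopropylcarbodiimide, dark) to the Barton ester F3. Irradiation with visible light in benzene at 10 °C with slow addition of t-BuSH should give decarboxylation, 6-exo-dig closure and hydrogen transfer to the vinyl radical, which returns to 14.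

3. Step 12 (conjugate reduction). Hydride transfer from the bulky copper hydride cluster to C7, a fully substituted β-carbon next to quaternary C8, may be too slow, so that the enoate is recovered while the hydride is consumed by water.

**Further compounds**

F1 | step 3 | allyl 2-(4-hydroxy-3,5-diiodo-2,6-dimethoxyphenyl)-2-methylpropanoate | C=CCOC(=O)C(C)(C)c1c(OC)c(I)c(O)c(I)c1OC
F2 | step 3 | allyl 2-(1-allyl-3,5-diiodo-2,6-dimethoxy-4-oxocyclohexa-2,5-dien-1-yl)-2-methylpropanoate | C=CCOC(=O)C(C)(C)C1(CC=C)C(OC)=C(I)C(=O)C(I)=C1OC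
F3 | step 10 | 2-thioxopyridin-1(2H)-yl ester (Barton ester) of acid 12 | COC(=O)C#CC[C@@]1(CC=C)C(=O)C=C(OC)[C@](CC=C)(C1=O)C(C)(C)C(=O)ON2C=CC=CC2=S
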